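**Plan**
- Numbering (elemane): the oxirane C1–C2 sits on quaternary C10 (methyl C14). C5 carries C4(=C3H2)–C15HO, C6 is the ester carbinol, and C7/C8 are the lactone fusion (C11=C13, C12=O, ring O on C8). C9 is the free carbinol.
- Enabling feature: in the cyclohexane C5–C6–C7–C8–C9–C10, the C6 carbinol is vicinal to C5, which bears a 2-propenyl-type unit (C4, C3, C15). This is the isopulegol pattern, so ring bond C5–C6 is cut to a C6 aldehyde and a C5=C4 isopropylidene alkene.
- Other cuts: before the ring bond, the oxirane O, the C15 oxygen, C11=C13, the C6 ester and the C6 configuration. After it, C9–C10 (allylboration) and C6–C7 (radical conjugate addition).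
- Forward order: the γ-lactone is present from the start. C6 is attached to C7, C9 is oxidised and joined to C10, the cyclohexane closes at C5–C6, and the oxirane closes last.
- Stereochemistry: C8 comes from the (R)-butenolide and C7 from anti addition. C9 follows Cornforth/Felkin–Anh control, and C10 follows the (Z)-boronate geometry in a closed chair. C5 and C6 come from the lactone-locked chair, C6 is then corrected by oxidation and bulky hydride, and C1 comes from C9–OH-directed epoxidation.

Key step: step 11

Convention: β is the ring face that carries the C10 methyl; α is the opposite face.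
Assumption: compound 1 is bought as the single (R) enantiomer; its stereocentre becomes C8, so the more common (S) antipode would give the mirror-image series.

**Step 1**
Reactants: 1 (R)-5-(hydroxymethyl)furan-2(5H)-one
Product: 2 (R)-5-[(tert-butyldimethylsilyloxy)methyl]furan-2(5H)-one
Conditions: TBSCl, imidazole, CH2Cl2, 0 °C to rt
Reagents that add atoms: tert-butyldimethylsilyl chloride, CC(C)(C)[Si](C)(C)Cl
Why: Imidazole-promoted silylation of a primary alcohol is mild enough for the base-sensitive butenolide, touches no stereocentre, and installs the bulky group that shields one ring face in the next step.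

**Step 2**
Reactants: 2 (R)-5-[(tert-butyldimethylsilyloxy)methyl]furan-2(5H)-one; 3 1,3-dioxolane (reactant and solvent)
Product: 4 (4R,5R)-5-[(tert-butyldimethylsilyloxy)methyl]-4-(1,3-dioxolan-2-yl)dihydrofuran-2(3H)-one (trans; acetal carbon = C6)
Conditions: Ph2CO (10 mol%), hν (medium-pressure Hg lamp, Pyrex), degassed 1,3-dioxolane, 0–10 °C
Reagents that add atoms: none
Why: Benzophenone-sensitised hydrogen abstraction gives the nucleophilic 1,3-dioxolan-2-yl radical, and its Giese-type conjugate addition to the butenolide β-carbon (C7) occurs anti to the C8 silyloxymethyl group, which sets the trans C7/C8 relationship.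

**Step 3**
Reactants: 4 trans silyl ether acetal lactone
Product: 5 (4R,5R)-4-(1,3-dioxolan-2-yl)-5-(hydroxymethyl)dihydrofuran-2(3H)-one
Conditions: Bu4NF, AcOH, THF, 0 °C to rt
Reagents that add atoms: none
Why: Fluoride desilylation buffered with acetic acid frees the primary alcohol without opening or shifting the lactone and without touching the acetal.

**Step 4**
Reactants: 5 primary alcohol
Product: 6 (2R,3R)-3-(1,3-dioxolan-2-yl)-5-oxotetrahydrofuran-2-carbaldehyde (C9 aldehyde; used crude)
Conditions: Dess–Martin periodinane, CH2Cl2, 0 °C to rt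
Reagents that add atoms: none
Why: Dess–Martin oxidation runs under near-neutral conditions, so the epimerisable α-acyloxy aldehyde should keep its C8 configuration.

**Step 5**
Reactants: 7 propyne
Product: 9 (Z)-2-(2-bromoprop-1-en-1-yl)-4,4,5,5-tetramethyl-1,3,2-dioxaborolane, via (Z)-(2-bromoprop-1-enyl)dibromoborane 8 (not isolated)
Conditions: BBr3, CH2Cl2, −78 °C to rt; then pinacol, −78 °C to rt
Reagents that add atoms: boron tribromide, BrB(Br)Br; pinacol, CC(C)(O)C(C)(C)O
Why: Bromoboration adds B and Br syn across propyne with boron on the terminal carbon (future C1), and esterification with pinacol fixes the (Z)-β-bromoalkenylboronate before it can isomerise.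

**Step 6**
Reactants: 9 (Z)-bromoalkenyl pinacol boronate; 10 2-methylprop-1-enylmagnesium bromide
Product: 12 2-[(1Z)-2,4-dimethylpenta-1,3-dien-1-yl]-4,4,5,5-tetramethyl-1,3,2-dioxaborolane, via 2-methylprop-1-enylzinc bromide 11 (not isolated)
Conditions: ZnBr2, THF, 0 °C; then 9, Pd(P(t-Bu)3)2 (2 mol%), THF, rt
Reagents that add atoms: none
Why: Negishi cross-coupling replaces the alkenyl bromide with retention at both sp2 carbons and, being base-free, leaves the C–B bond alone, so the isobutenyl group (C5=C4) ends up cis to boron.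

**Step 7**
Reactants: 12 (1Z)-dienyl pinacol boronate
Product: 14 2-[(2Z)-3,5-dimethylhexa-2,4-dien-1-yl]-4,4,5,5-tetramethyl-1,3,2-dioxaborolane, via lithium chloromethyl boronate complex 13 (not isolated)
Conditions: BrCH2Cl, n-BuLi, THF, −78 °C to rt
Reagents that add atoms: bromochloromethane, ClCBr
Why: In this Matteson homologation, chloromethyllithium made in situ adds to boron and the alkenyl group migrates 1,2 with loss of chloride, which inserts C2 with retention of alkene geometry and avoids any ionisable dienyl halide that could scramble E/Z.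

**Step 8**
Reactants: 6 C9 aldehyde; 14 (2Z)-dienyl pinacol boronate
Product: 16 (4R,5R)-4-(1,3-dioxolan-2-yl)-5-[(1S,2S)-1-hydroxy-2,4-dimethyl-2-vinylpent-3-en-1-yl]dihydrofuran-2(3H)-one (9S;10S), via pinacol borate ester 15 (not isolated)
Conditions: toluene, 4 Å MS, rt to 40 °C; then pH 7 buffer
Reagents that add atoms: none
Why: Allylboration through a closed Zimmerman–Traxler chair joins γ-carbon C10 to C9 and places the methyl (trans to CH2B) anti and the isobutenyl (cis to CH2B) syn to O9, which fixes C10 relative to C9, while the Cornforth/polar Felkin–Anh bias of the α-acyloxy aldehyde, sharpened by the (Z)-γ-substituent, should give the 8,9-anti carbinol.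

**Step 9**
Reactants: 16 homoallylic alcohol
Product: 17 (4R,5R)-5-[(1S,2S)-1-(tert-butyldimethylsilyloxy)-2,4-dimethyl-2-vinylpent-3-en-1-yl]-4-(1,3-dioxolan-2-yl)dihydrofuran-2(3H)-one
Conditions: TBSOTf, 2,6-lutidine, CH2Cl2, −78 to 0 °C
Reagents that add atoms: tert-butyldimethylsilyl triflate, CC(C)(C)[Si](C)(C)OS(=O)(=O)C(F)(F)F
Why: Silyl triflate silylation is strong enough for the neopentyl-type C9 carbinol and blocks lactol formation with the later C6 aldehyde.

**Step 10**
Reactants: 17 TBS ether acetal
Product: 19 (2R,3R)-2-[(1S,2S)-1-(tert-butyldimethylsilyloxy)-2,4-dimethyl-2-vinylpent-3-en-1-yl]-5-oxotetrahydrofuran-3-carbaldehyde (ene precursor), via lutidinium triflate salt 18 (not isolated)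
Conditions: TESOTf, 2,6-lutidine (excess), CH2Cl2, 0 °C; then H2O
Reagents that add atoms: water, O
Why: In this silyl triflate/lutidine acetal cleavage, excess lutidine should capture the activated acetal faster than the hindered alkene can, and water then hydrolyses the salt near neutrality, so the TBS ether, the 1,4-diene and the epimerisable β-acyloxy aldehyde (C7) survive.

**Step 11**
Reactants: 19 trans-lactone aldehyde
Product: 21 (3aS,4R,5S,6S,7S,7aR)-7-(tert-butyldimethylsilyloxy)-4-hydroxy-6-methyl-5-(prop-1-en-2-yl)-6-vinylhexahydrobenzofuran-2(3H)-one (6α-OH and 5β-isopropenyl equatorial; 10β-methyl and 9α-OTBS axial), via chloro(methyl)aluminium alkoxide 20 (not isolated)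
Conditions: Me2AlCl (2.5 equiv), CH2Cl2, −78 to −20 °C; then 1 M HCl, 0 °C
Reagents that add atoms: none
Why: Me2AlCl binds the aldehyde oxygen (a second equivalent sits on the lactone carbonyl), C5 of the C5=C4 alkene attacks C6 while a hydrogen of the C4 methyl cis to H5 passes to O6 in one asynchronous six-centre event that leaves the C4=C3 isopropenyl group, and the product–aluminium complex then loses methane to give 20, which removes the proton that would start cationic side reactions. The closest known reaction is the Lewis-acid type 1 intramolecular carbonyl-ene cyclisation of citronellal to isopulegol, with C7–C8–C9–C10 as the tether. The cyclohexane closes 6-exo-trig at the aldehyde carbon through a chair-like array, and the ene π bond also stays outside the new ring. The trans lactone can only span two equatorial bonds (C7–C11 and C8–O), which fixes the chair with the C10 methyl and the C9 silyl ether axial, so C4 takes the equatorial site on C5 (trans to the C10 vinyl group) because the axial site would be syn-diaxial to the C9 silyloxy group. The aluminium-bearing O6 also goes equatorial, away from the axial C10 methyl and H8, which sets C6 as the 6α carbinol trans to C4. The step needs selectivity for C5=C4 over the vinyl group and for the aldehyde over the lactone, plus integrity at C7: the vinyl group is less nucleophilic and has no allylic hydrogen, the lactone carbonyl is a much poorer enophile, and the cold, non-basic, proton-scavenging medium gives the β-acyloxy aldehyde no route to enolise or eliminate.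

**Step 12**
Reactants: 21 6α-alcohol
Product: 22 C6 ketone (5β-isopropenyl; 10β-methyl; 10α-vinyl; 9α-OTBS; trans lactone kept)
Conditions: Dess–Martin periodinane, CH2Cl2, rt
Reagents that add atoms: none
Why: Dess–Martin oxidation of the secondary alcohol is neutral enough to avoid conjugation of the isopropenyl group (isopulegone-to-pulegone type), epimerisation at C5 or C7, and β-elimination of the lactone carboxylate.

**Step 13**
Reactants: 22 C6 ketone
Product: 24 6β (axial) alcohol (C6 epimer of 21), via lithium 6β-alkoxide 23 (not isolated)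
Conditions: LiBH(s-Bu)3, THF, −78 °C; AcOH, −78 °C; then H2O2, pH 7 buffer, 0 °C
Reagents that add atoms: none
Why: In this bulky trialkylborohydride reduction (isopulegone-to-neoisopulegol type), the axial trajectory on the β face is closed by the axial C10 methyl and H8, so hydride enters equatorially from the α face to give the axial 6β carbinol, and the cold acetic acid quench should prevent alkoxide translactonisation to C6.

**Step 14**
Reactants: 24 6β-alcohol
Product: 25 6β-isobutyrate
Conditions: (i-PrCO)2O, DMAP, pyridine, 40 °C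
Reagents that add atoms: isobutyric anhydride, CC(C)C(=O)OC(=O)C(C)C
Why: DMAP-catalysed acylation through the acylpyridinium ion can reach the hindered axial alcohol, and it is done before any Michael acceptor is present so that forcing conditions cause no harm.

**Step 15**
Reactants: 25 6β-isobutyrate
Product: 29 α-methylene lactone (C11=C13), via lithium lactone enolate 26 (not isolated), via Mannich base 27 (not isolated), via trimethylammonium iodide 28 (not isolated)
Conditions: LiN(SiMe3)2 (1.05 equiv), THF, −78 °C; CH2=NMe2+ I−, −78 °C to rt; MeI, THF, rt; aq NaHCO3, CH2Cl2, rt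
Reagents that add atoms: Eschenmoser's salt, C=[N+](C)C.[I-]
Why: In this Eschenmoser methylenation, the lactone C11 methylene is clearly more acidic and less hindered than the tertiary α-CH of the isobutyrate, so one equivalent of the mild amide base should enolise only the lactone, and the Mannich base is then quaternised and loses trimethylamine by E1cB elimination, which erases the transient C11 centre.

**Step 16**
Reactants: 29 α-methylene lactone
Product: 31 C15 enal (5β-acrolein unit; 9α-OTBS; 10α-vinyl), via allylic alcohol 30 (not isolated)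
Conditions: SeO2 (1.2 equiv), 1,4-dioxane, 80 °C
Reagents that add atoms: selenium dioxide, O=[Se]=O
Why: Riley oxidation engages only the electron-rich C4=C3 alkene (the vinyl group has no allylic hydrogen and C11=C13 is electron-poor) by ene reaction and [2,3]-shift at the methyl rather than at the hindered, ester-deactivated C5–H, and the allylic alcohol is oxidised on to the enal in the same flask.

**Step 17**
Reactants: 31 silyl ether enal
Product: 32 9α-alcohol
Conditions: HF·pyridine, THF, 0 °C to rt
Reagents that add atoms: none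
Why: Acidic fluoride desilylation removes the hindered axial TBS ether without the basic conditions that would damage the enal, the α-methylene lactone or the ester.

**Step 18**
Reactants: 32 9α-alcohol
Product: 33 target, (1R,5R,6S,7S,8R,9S,10S)-1,2-epoxy-9-hydroxy-6-isobutyryloxy-15-oxoelema-3,11(13)-dien-12,8-olide
Conditions: VO(acac)2 (10 mol%), t-BuOOH (decane), CH2Cl2, 0 °C to rt
Reagents that add atoms: tert-butyl hydroperoxide, CC(C)(C)OO
Why: In this hydroxyl-directed vanadium-catalysed epoxidation of a homoallylic alcohol, the vinyl group is the only non-deactivated alkene left, and the ring-fixed gauche O9–C9–C10–C1 array allows a single chair-like vanadate transition state with C2 swung under the ring anti to the axial C10 methyl, so oxygen should reach the alkene face turned toward O9 and give (1R).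

**Compound list**
1 | (R)-5-(hydroxymethyl)furan-2(5H)-one | O=C1O[C@@H](CO)C=C1 | starting material
2 | (R)-5-[(tert-butyldimethylsilyloxy)methyl]furan-2(5H)-one | O=C1O[C@@H](CO[Si](C)(C)C(C)(C)C)C=C1 | intermediate
3 | 1,3-dioxolane | C1COCO1 | starting material
4 | (4R,5R)-5-[(tert-butyldimethylsilyloxy)methyl]-4-(1,3-dioxolan-2-yl)dihydrofuran-2(3H)-one | C1C(=O)O[C@@H](CO[Si](C)(C)C(C)(C)C)[C@@H]1C2OCCO2 | intermediate
5 | (4R,5R)-4-(1,3-dioxolan-2-yl)-5-(hydroxymethyl)dihydrofuran-2(3H)-one | C1C(=O)O[C@@H](CO)[C@@H]1C2OCCO2 | intermediate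
6 | (2R,3R)-3-(1,3-dioxolan-2-yl)-5-oxotetrahydrofuran-2-carbaldehyde | C1C(=O)O[C@@H](C=O)[C@@H]1C2OCCO2 | intermediate
7 | propyne | CC#C | starting material
8 | (Z)-(2-bromoprop-1-enyl)dibromoborane | C/C(Br)=C/B(Br)Br | intermediate (not isolated)
9 | (Z)-2-(2-bromoprop-1-en-1-yl)-4,4,5,5-tetramethyl-1,3,2-dioxaborolane | C/C(Br)=C/B1OC(C)(C)C(C)(C)O1 | intermediate
10 | 2-methylprop-1-enylmagnesium bromide | CC(C)=C[Mg]Br | starting material
11 | 2-methylprop-1-enylzinc bromide | CC(C)=C[Zn]Br | intermediate (not isolated)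
12 | 2-[(1Z)-2,4-dimethylpenta-1,3-dien-1-yl]-4,4,5,5-tetramethyl-1,3,2-dioxaborolane | C/C(C=C(C)C)=C/B1OC(C)(C)C(C)(C)O1 | intermediate
13 | lithium (chloromethyl)[(1Z)-2,4-dimethylpenta-1,3-dienyl]pinacolatoborate | [Li+].C/C(C=C(C)C)=C/[B-]1(CCl)OC(C)(C)C(C)(C)O1 | intermediate (not isolated)
14 | 2-[(2Z)-3,5-dimethylhexa-2,4-dien-1-yl]-4,4,5,5-tetramethyl-1,3,2-dioxaborolane | C/C(C=C(C)C)=C/CB1OC(C)(C)C(C)(C)O1 | intermediate
15 | pinacol borate ester of 16 | C1C(=O)O[C@@H]([C@@H](OB3OC(C)(C)C(C)(C)O3)[C@@](C)(C=C)C=C(C)C)[C@@H]1C2OCCO2 | intermediate (not isolated)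
16 | (4R,5R)-4-(1,3-dioxolan-2-yl)-5-[(1S,2S)-1-hydroxy-2,4-dimethyl-2-vinylpent-3-en-1-yl]dihydrofuran-2(3H)-one | C1C(=O)O[C@@H]([C@@H](O)[C@@](C)(C=C)C=C(C)C)[C@@H]1C2OCCO2 | intermediate
17 | C9 TBS ether of 16 | C1C(=O)O[C@@H]([C@@H](O[Si](C)(C)C(C)(C)C)[C@@](C)(C=C)C=C(C)C)[C@@H]1C2OCCO2 | intermediate
18 | 1-[C6-(2-triethylsilyloxyethoxy)alkyl]-2,6-lutidinium triflate (C6 undefined) | C1C(=O)O[C@@H]([C@@H](O[Si](C)(C)C(C)(C)C)[C@@](C)(C=C)C=C(C)C)[C@@H]1C(OCCO[Si](CC)(CC)CC)[n+]2c(C)cccc2C.[O-]S(=O)(=O)C(F)(F)F | intermediate (not isolated)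
19 | (2R,3R)-2-[(1S,2S)-1-(tert-butyldimethylsilyloxy)-2,4-dimethyl-2-vinylpent-3-en-1-yl]-5-oxotetrahydrofuran-3-carbaldehyde | C1C(=O)O[C@@H]([C@@H](O[Si](C)(C)C(C)(C)C)[C@@](C)(C=C)C=C(C)C)[C@@H]1C=O | intermediate (key-step precursor)
20 | chloro(methyl)aluminium 6α-alkoxide of 21 | C1C(=O)O[C@@H]2[C@@H]1[C@H](O[Al](C)Cl)[C@@H](C(C)=C)[C@](C)(C=C)[C@@H]2O[Si](C)(C)C(C)(C)C | intermediate (not isolated)
21 | (3aS,4R,5S,6S,7S,7aR)-7-(tert-butyldimethylsilyloxy)-4-hydroxy-6-methyl-5-(prop-1-en-2-yl)-6-vinylhexahydrobenzofuran-2(3H)-one | C1C(=O)O[C@@H]2[C@@H]1[C@H](O)[C@@H](C(C)=C)[C@](C)(C=C)[C@@H]2O[Si](C)(C)C(C)(C)C | intermediate (key-step product)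
22 | C6 ketone | C1C(=O)O[C@@H]2[C@@H]1C(=O)[C@@H](C(C)=C)[C@](C)(C=C)[C@@H]2O[Si](C)(C)C(C)(C)C | intermediate
23 | lithium 6β-alkoxide | C1C(=O)O[C@@H]2[C@@H]1[C@@H](O[Li])[C@@H](C(C)=C)[C@](C)(C=C)[C@@H]2O[Si](C)(C)C(C)(C)C | intermediate (not isolated)
24 | 6β (axial) alcohol | C1C(=O)O[C@@H]2[C@@H]1[C@@H](O)[C@@H](C(C)=C)[C@](C)(C=C)[C@@H]2O[Si](C)(C)C(C)(C)C | intermediate
25 | 6β-isobutyrate | C1C(=O)O[C@@H]2[C@@H]1[C@@H](OC(=O)C(C)C)[C@@H](C(C)=C)[C@](C)(C=C)[C@@H]2O[Si](C)(C)C(C)(C)C | intermediate
26 | lithium lactone enolate | C1=C(O[Li])O[C@@H]2[C@@H]1[C@@H](OC(=O)C(C)C)[C@@H](C(C)=C)[C@](C)(C=C)[C@@H]2O[Si](C)(C)C(C)(C)C | intermediate (not isolated)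
27 | C11 dimethylaminomethyl lactone (C11 undefined) | CN(C)CC1C(=O)O[C@@H]2[C@@H]1[C@@H](OC(=O)C(C)C)[C@@H](C(C)=C)[C@](C)(C=C)[C@@H]2O[Si](C)(C)C(C)(C)C | intermediate (not isolated)
28 | C11 trimethylammoniomethyl lactone iodide | C[N+](C)(C)CC1C(=O)O[C@@H]2[C@@H]1[C@@H](OC(=O)C(C)C)[C@@H](C(C)=C)[C@](C)(C=C)[C@@H]2O[Si](C)(C)C(C)(C)C.[I-] | intermediate (not isolated)
29 | α-methylene lactone | C=C1C(=O)O[C@@H]2[C@@H]1[C@@H](OC(=O)C(C)C)[C@@H](C(C)=C)[C@](C)(C=C)[C@@H]2O[Si](C)(C)C(C)(C)C | intermediate
30 | C15 allylic alcohol | C=C1C(=O)O[C@@H]2[C@@H]1[C@@H](OC(=O)C(C)C)[C@@H](C(=C)CO)[C@](C)(C=C)[C@@H]2O[Si](C)(C)C(C)(C)C | intermediate (not isolated)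
31 | C15 enal, 9α-OTBS | C=C1C(=O)O[C@@H]2[C@@H]1[C@@H](OC(=O)C(C)C)[C@@H](C(=C)C=O)[C@](C)(C=C)[C@@H]2O[Si](C)(C)C(C)(C)C | intermediate
32 | C15 enal, 9α-OH | C=C1C(=O)O[C@@H]2[C@@H]1[C@@H](OC(=O)C(C)C)[C@@H](C(=C)C=O)[C@](C)(C=C)[C@@H]2O | intermediate
33 | CNP0496100.1 | C=C1C(=O)O[C@@H]2[C@@H]1[C@@H](OC(=O)C(C)C)[C@@H](C(=C)C=O)[C@](C)([C@@H]1CO1)[C@@H]2O | target

**Totals**
- Total step count: 18.
- Longest linear sequence: 15 (steps 1–4, then 8–18). The boronate branch (steps 5–7) is convergent.

**Steps most likely to fail**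

1. **Step 11.** The closure must form a bond next to quaternary C10 and build a trans-fused bicycle.
   - If closure is slow, several processes can overtake it: methyl transfer from aluminium to the aldehyde, stepwise cationic capture by chloride, proton loss to a more substituted alkene, or enolisation at C7 followed by loss of the lactone carboxylate.
   - The fallback keeps the C5–C6 disconnection but replaces the pericyclic event with an organochromium allylation, and it sets out from 17.
   - SeO2 (cat.)/t-BuOOH oxidises the C4 methyl trans to C10 to the (E)-allylic alcohol F1, and Appel bromination (CBr4, PPh3) gives the allylic bromide F2.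
   - TESOTf/2,6-lutidine converts the acetal into the lutidinium salt F3, which water hydrolyses to the bromo aldehyde F4.
   - CrCl2 in THF then effects an intramolecular Nozaki–Hiyama allylation, in which γ-attack of the allylchromium at C5 through the same lactone-locked chair gives the chromium alkoxide F5. Aqueous work-up returns to the route at 21.

2. **Step 8.** The conjugated, γ,γ-disubstituted pinacol boronate may add slowly.
   - Slow addition leaves time for hydration or C8 enolisation of the aldehyde, and the facial bias of the substrate alone may be insufficient.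
   - The fallback moves to reagent control and sets out from 14.
   - Transesterification with diethanolamine gives the diethanolamine boronate F6, and exchange with (R,R)-diisopropyl tartrate (Et2O/brine) gives the tartrate boronate F7.
   - The more electrophilic boron of F7 should allow addition to 6 in toluene with 4 Å MS at −78 °C.
   - This tartrate enantiomer is the one expected to reinforce anti addition to (R)-configured α-alkoxy aldehydes, so the pairing is matched.
   - The tartrate borate ester F8 is hydrolysed on work-up, which returns to the route at 16.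

3. **Step 18.** The neopentyl, monosubstituted alkene may be epoxidised slowly.
   - A slow reaction can bring poor facial selectivity or competing oxidation of the C9 carbinol.
   - The fallback replaces substrate direction with catalyst-controlled resolution and sets out from 32.
   - Buffered mCPBA gives 33 together with the (1S)-epoxide F9.
   - Hydrolytic kinetic resolution follows, using (R,R)-(salen)Co(OAc) and water, where salen is the dianion of N,N′-bis(3,5-di-tert-butylsalicylidene)-1,2-cyclohexanediamine. This catalyst enantiomer normally leaves (R)-alkyloxiranes untouched, so it should hydrolyse only F9, to the (1S)-1,2-diol F10.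
   - F10 is removed by chromatography, leaving 33.

**Further compounds**
F1 | step 11 | (E)-allylic alcohol of 17 (C4 methyl trans to C10 hydroxylated) | C1C(=O)O[C@@H]([C@@H](O[Si](C)(C)C(C)(C)C)[C@@](C)(C=C)/C=C(\C)CO)[C@@H]1C2OCCO2
F2 | step 11 | (E)-allylic bromide | C1C(=O)O[C@@H]([C@@H](O[Si](C)(C)C(C)(C)C)[C@@](C)(C=C)/C=C(\C)CBr)[C@@H]1C2OCCO2
F3 | step 11 | lutidinium triflate salt of the bromide (C6 undefined) | C1C(=O)O[C@@H]([C@@H](O[Si](C)(C)C(C)(C)C)[C@@](C)(C=C)/C=C(\C)CBr)[C@@H]1C(OCCO[Si](CC)(CC)CC)[n+]2c(C)cccc2C.[O-]S(=O)(=O)C(F)(F)F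
F4 | step 11 | bromo aldehyde | C1C(=O)O[C@@H]([C@@H](O[Si](C)(C)C(C)(C)C)[C@@](C)(C=C)/C=C(\C)CBr)[C@@H]1C=O
F5 | step 11 | dichlorochromium 6α-alkoxide of 21 | C1C(=O)O[C@@H]2[C@@H]1[C@H](O[Cr](Cl)Cl)[C@@H](C(C)=C)[C@](C)(C=C)[C@@H]2O[Si](C)(C)C(C)(C)C
F6 | step 8 | diethanolamine (2Z)-3,5-dimethylhexa-2,4-dienylboronate | C/C(C=C(C)C)=C/CB1OCCNCCO1
F7 | step 8 | diisopropyl (4R,5R)-2-[(2Z)-3,5-dimethylhexa-2,4-dienyl]-1,3,2-dioxaborolane-4,5-dicarboxylate | C/C(C=C(C)C)=C/CB1O[C@@H](C(=O)OC(C)C)[C@H](C(=O)OC(C)C)O1
F8 | step 8 | tartrate borate ester of 16 | C1C(=O)O[C@@H]([C@@H](OB3O[C@@H](C(=O)OC(C)C)[C@H](C(=O)OC(C)C)O3)[C@@](C)(C=C)C=C(C)C)[C@@H]1C2OCCO2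
F9 | step 18 | (1S)-epoxide, C1 epimer of 33 | C=C1C(=O)O[C@@H]2[C@@H]1[C@@H](OC(=O)C(C)C)[C@@H](C(=C)C=O)[C@](C)([C@H]1CO1)[C@@H]2O
F10 | step 18 | (1S)-1,2-diol from F9 | C=C1C(=O)O[C@@H]2[C@@H]1[C@@H](OC(=O)C(C)C)[C@@H](C(=C)C=O)[C@](C)([C@H](O)CO)[C@@H]2O
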